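**Plan** (locants are those of the benzofuranone core: O1, C2=O, C3=CH2, C3a, C4–O, C5 side chain, C6–CH3, C7H2, C7a–O1)

1. Retrosynthesis: first the two isobutyrates; then C3a–C7a together with C2–C3 and C2–O1, so the fused α-methylene-γ-butyrolactone becomes a terminal allene, an aldehyde and CO; then the allene to a propargylic ether and the C4–alkyne bond; then the Z-tetrasubstituted C5=C6 alkene to a 2-alkyl-3-methylcyclopentenone cut at C(=O)–CH2; finally the cyclopentenone to (S)-citronellal and methyl vinyl ketone.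
2. Forward: Stetter reaction and aldol condensation build the cyclopentenone; α-ketol cleavage opens it to a Z-enal acetal; alkynylation and SN2′ reduction give the allenyl carbinol; one carbonylative [2+2+1] step closes the cyclohexene and the lactone together; desilylation and double acylation finish.
3. Stereochemistry: the side-chain centre comes from (S)-citronellal, the alkene geometry from the cyclopentenone ring, C4 from a ligand-controlled alkynylation, and C3a and C7a from C4 in the key step.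
4. Enabling feature: the exocyclic CH2, C3 and C3a are the three carbons of an allene, C7a–O1 is an aldehyde and C2 is the only atom missing, so the lactone cis-fused to the cyclohexene is the retron of an allenic hetero-Pauson–Khand reaction; the Z alkene C5=C6 holds allene and aldehyde cis.

Key step: step 12

Assumption: in step 9 the ProPhenol antipode written, (S,S), is taken to be the one that gives the (4S)-carbinol; the sense is set by the ligand alone, so its mirror image is used if the other face is attacked. TBS = tert-butyldimethylsilyl, TBDPS = tert-butyldiphenylsilyl.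

**Route**

Step 1
Reactants: 1 (S)-citronellal; 2 methyl vinyl ketone
Product: 3 (7S)-7,11-dimethyldodec-10-ene-2,5-dione
Conditions: 3-benzyl-5-(2-hydroxyethyl)-4-methylthiazolium chloride (10 mol %), Et3N (cat.), EtOH, 80 °C
Reagents that add atoms: none
Why: Stetter reaction, in which the thiazolium-derived acyl anion equivalent of the aliphatic aldehyde adds 1,4 to the enone to give the 1,4-diketone, the stereocentre lying beta to the new ketone and staying untouched.

Step 2
Reactants: 3 (7S)-7,11-dimethyldodec-10-ene-2,5-dione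
Product: 4 3-methyl-2-[(2S)-6-methylhept-5-en-2-yl]cyclopent-2-en-1-one
Conditions: 2 % aq NaOH, EtOH, reflux
Reagents that add atoms: none
Why: Intramolecular aldol condensation of a 2,5-diketone (jasmone-type closure) should give the more substituted, tetrasubstituted enone, whose ring later fixes the alkene geometry.

Step 3
Reactants: 4 3-methyl-2-[(2S)-6-methylhept-5-en-2-yl]cyclopent-2-en-1-one
Product: 6 2-[(2S)-5-hydroxypentan-2-yl]-3-methylcyclopent-2-en-1-one, via aldehyde 5 (not isolated)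
Conditions: O3, CH2Cl2/MeOH, Sudan Red 7B, −78 °C; Me2S; then NaBH4, −78 °C
Reagents that add atoms: ozone, O=[O+][O-]
Why: Ozonolysis to a dye end-point should cleave the electron-rich trisubstituted alkene before the deactivated enone alkene, and borohydride at −78 °C should reduce the aldehyde but not the enone.

Step 4
Reactants: 6 2-[(2S)-5-hydroxypentan-2-yl]-3-methylcyclopent-2-en-1-one
Product: 7 2-[(2S)-5-(TBDPS-oxy)pentan-2-yl]-3-methylcyclopent-2-en-1-one
Conditions: TBDPSCl, imidazole, DMF, rt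
Reagents that add atoms: tert-butyl(chloro)diphenylsilane, CC(C)(C)[Si](Cl)(c1ccccc1)c1ccccc1
Why: Standard silylation of a primary alcohol gives an ether that should survive base, hydride, mild acid and the later silyl triflate steps.

Step 5
Reactants: 7 2-[(2S)-5-(TBDPS-oxy)pentan-2-yl]-3-methylcyclopent-2-en-1-one
Product: 9 5-hydroxy-3-methyl-2-[(2S)-5-(TBDPS-oxy)pentan-2-yl]cyclopent-2-en-1-one (both C5 epimers), via potassium dienolate 8 (not isolated)
Conditions: KN(SiMe3)2, THF, −78 °C; then 3-phenyl-2-(phenylsulfonyl)oxaziridine, −78 °C; aq NH4Cl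
Reagents that add atoms: 3-phenyl-2-(phenylsulfonyl)oxaziridine, O=S(=O)(N1OC1c1ccccc1)c1ccccc1
Why: Kinetic deprotonation at the alpha′ methylene gives the cross-conjugated enolate, which the N-sulfonyloxaziridine hydroxylates (enolate oxidation); the new carbinol centre is destroyed in step 6, so both epimers serve.

Step 6
Reactants: 9 5-hydroxy-3-methyl-2-[(2S)-5-(TBDPS-oxy)pentan-2-yl]cyclopent-2-en-1-one
Product: 11 methyl (2Z)-5,5-dimethoxy-3-methyl-2-[(2S)-5-(TBDPS-oxy)pentan-2-yl]pent-2-enoate, via aldehyde ester 10 (not isolated)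
Conditions: Pb(OAc)4, MeOH/benzene, 0 °C; then HC(OMe)3, PPTS (cat.), rt
Reagents that add atoms: methanol, CO; trimethyl orthoformate, COC(OC)OC
Why: Lead tetraacetate in methanol cleaves the α-ketol (ketol cleavage) into a methyl ester at the former carbonyl carbon and an aldehyde at the carbinol carbon; because the ring held the two ends cis the tetrasubstituted alkene should emerge Z, and the saturated aldehyde is acetalised in the same flask.

Step 7
Reactants: 11 methyl (2Z)-5,5-dimethoxy-3-methyl-2-[(2S)-5-(TBDPS-oxy)pentan-2-yl]pent-2-enoate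
Product: 12 (2Z)-5,5-dimethoxy-3-methyl-2-[(2S)-5-(TBDPS-oxy)pentan-2-yl]pent-2-en-1-ol
Conditions: i-Bu2AlH, CH2Cl2, −78 to 0 °C; neutral tartrate work-up
Reagents that add atoms: none
Why: Hydride reduction of the conjugated ester to the allylic alcohol leaves acetal, silyl ether and alkene geometry untouched.

Step 8
Reactants: 12 (2Z)-5,5-dimethoxy-3-methyl-2-[(2S)-5-(TBDPS-oxy)pentan-2-yl]pent-2-en-1-ol
Product: 13 (2Z)-5,5-dimethoxy-3-methyl-2-[(2S)-5-(TBDPS-oxy)pentan-2-yl]pent-2-enal
Conditions: MnO2, CH2Cl2, rt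
Reagents that add atoms: none
Why: Allylic oxidation with manganese dioxide is neutral and should keep the Z geometry of the enal.

Step 9
Reactants: 13 (2Z)-5,5-dimethoxy-3-methyl-2-[(2S)-5-(TBDPS-oxy)pentan-2-yl]pent-2-enal; 14 2-(prop-2-yn-1-yloxy)oxane
Product: 16 (4S,5Z)-8,8-dimethoxy-6-methyl-1-(oxan-2-yloxy)-5-[(2S)-5-(TBDPS-oxy)pentan-2-yl]oct-5-en-2-yn-4-ol, via alkynylzinc 15 (not isolated)
Conditions: Me2Zn, (S,S)-ProPhenol (20 mol %), Ph3PO (40 mol %), toluene, 0 °C
Reagents that add atoms: none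
Why: Catalytic asymmetric alkynylation of an enal, in which the dinuclear zinc–ProPhenol complex delivers the zinc acetylide to one aldehyde face, so the C4 carbinol is set by the ligand and independently of the remote side-chain centre.

Step 10
Reactants: 16 (4S,5Z)-8,8-dimethoxy-6-methyl-1-(oxan-2-yloxy)-5-[(2S)-5-(TBDPS-oxy)pentan-2-yl]oct-5-en-2-yn-4-ol
Product: 17 (4S,5Z)-8,8-dimethoxy-6-methyl-5-[(2S)-5-(TBDPS-oxy)pentan-2-yl]octa-1,2,5-trien-4-ol
Conditions: LiAlH4, Et2O, 0 °C to reflux
Reagents that add atoms: none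
Why: Hydroxyl-directed SN2′ reduction of a 4-alkoxybut-2-yn-1-ol, in which the alkoxyaluminate delivers hydride to the proximal alkyne carbon and the vinylalane expels the oxanyloxy group, should give the terminal allene without touching the carbinol centre.

Step 11
Reactants: 17 (4S,5Z)-8,8-dimethoxy-6-methyl-5-[(2S)-5-(TBDPS-oxy)pentan-2-yl]octa-1,2,5-trien-4-ol
Product: 20 (3Z,5S)-5-(TBS-oxy)-3-methyl-4-[(2S)-5-(TBDPS-oxy)pentan-2-yl]octa-3,6,7-trienal, via silyl ether acetal 18 (not isolated), via collidinium salt 19 (not isolated)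
Conditions: TBSOTf, 2,6-lutidine, CH2Cl2, −78 °C; then Et3SiOTf, 2,4,6-collidine, 0 °C; then H2O
Reagents that add atoms: tert-butyldimethylsilyl triflate, CC(C)(C)[Si](C)(C)OS(=O)(=O)C(F)(F)F; water, O
Why: Silyl triflate with lutidine silylates the hindered secondary alcohol, and silyl triflate with collidine turns the dimethyl acetal into a pyridinium salt that water hydrolyses to the aldehyde, a non-acidic deacetalisation that should spare silyl ethers, allene and the β,γ-unsaturated aldehyde.

Step 12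
Reactants: 20 (3Z,5S)-5-(TBS-oxy)-3-methyl-4-[(2S)-5-(TBDPS-oxy)pentan-2-yl]octa-3,6,7-trienal
Product: 21 (3aR,4S,7aR)-4-(TBS-oxy)-5-[(2S)-5-(TBDPS-oxy)pentan-2-yl]-6-methyl-3-methylidene-3a,4,7,7a-tetrahydro-1-benzofuran-2(3H)-one
Conditions: Ru3(CO)12 (5 mol %), CO (20 atm), 1,4-dioxane, 120 °C
Reagents that add atoms: carbon monoxide, [C-]#[O+]
Why: Zerovalent ruthenium binds the aldehyde C=O and the proximal allene π bond and couples them oxidatively to an oxaruthenacyclopentane, which forms C3a–C7a and closes the six-membered carbocycle in a 6-exo sense onto the internal allene carbon; CO then inserts into the Ru–C(sp2) bond and C–O reductive elimination closes the five-membered lactone, leaving the allene terminus as the exocyclic methylene. The closest known reaction type is the allenic hetero-Pauson–Khand reaction, the [2+2+1] cyclocarbonylation of ω-allenyl aldehydes to bicyclic α-methylene-γ-butyrolactones. C7a is set by the cis annulation of the five-membered metallacycle onto the forming cyclohexene, so the ring fusion should be cis. C3a is set by the C4 silyloxy centre: the bulky OTBS group should take the convex face of the forming bicycle, away from the metal-bound vinyl carbon and its methylene, which places O4 trans to C3. The step needs proximal over distal allene π-bond selectivity, secured by a six- against an eight-membered ring, and carbonyl–allene coupling without alkene participation, secured by the inert tetrasubstituted alkene, which only holds the partners cis.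

Step 13
Reactants: 21 (3aR,4S,7aR)-4-(TBS-oxy)-5-[(2S)-5-(TBDPS-oxy)pentan-2-yl]-6-methyl-3-methylidene-3a,4,7,7a-tetrahydro-1-benzofuran-2(3H)-one
Product: 22 (3aS,4S,7aR)-4-hydroxy-5-[(2S)-5-hydroxypentan-2-yl]-6-methyl-3-methylidene-3a,4,7,7a-tetrahydro-1-benzofuran-2(3H)-one
Conditions: HF·pyridine, pyridine, THF, 0 °C to rt
Reagents that add atoms: none
Why: Buffered fluoride desilylation should remove both silyl ethers without conjugate addition to the α-methylene lactone; the 3a descriptor changes only through ligand priorities.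

Step 14
Reactants: 22 (3aS,4S,7aR)-4-hydroxy-5-[(2S)-5-hydroxypentan-2-yl]-6-methyl-3-methylidene-3a,4,7,7a-tetrahydro-1-benzofuran-2(3H)-one
Product: 23 (4S)-4-[(3aR,4S,7aR)-6-methyl-3-methylidene-4-(2-methylpropanoyloxy)-2-oxo-2,3,3a,4,7,7a-hexahydro-1-benzofuran-5-yl]pentyl 2-methylpropanoate
Conditions: isobutyric anhydride, Et3N, DMAP (cat.), CH2Cl2, 0 °C to rt
Reagents that add atoms: isobutyric anhydride, CC(C)C(=O)OC(=O)C(C)C
Why: DMAP-catalysed acylation esterifies the primary and the secondary allylic hydroxyl with retention at C4, giving the target.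

**Compound list**

1 | (S)-citronellal, (3S)-3,7-dimethyloct-6-enal | O=CC[C@@H](C)CCC=C(C)C | starting material
2 | methyl vinyl ketone, but-3-en-2-one | CC(=O)C=C | starting material
3 | (7S)-7,11-dimethyldodec-10-ene-2,5-dione | CC(=O)CCC(=O)C[C@@H](C)CCC=C(C)C | intermediate
4 | 3-methyl-2-[(2S)-6-methylhept-5-en-2-yl]cyclopent-2-en-1-one | CC1=C([C@@H](C)CCC=C(C)C)C(=O)CC1 | intermediate
5 | (4S)-4-(2-methyl-5-oxocyclopent-1-en-1-yl)pentanal | CC1=C([C@@H](C)CCC=O)C(=O)CC1 | intermediate
6 | 2-[(2S)-5-hydroxypentan-2-yl]-3-methylcyclopent-2-en-1-one | CC1=C([C@@H](C)CCCO)C(=O)CC1 | intermediate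
7 | 2-[(2S)-5-(TBDPS-oxy)pentan-2-yl]-3-methylcyclopent-2-en-1-one | CC1=C([C@@H](C)CCCO[Si](c2ccccc2)(c2ccccc2)C(C)(C)C)C(=O)CC1 | intermediate
8 | potassium 4-methyl-5-[(2S)-5-(TBDPS-oxy)pentan-2-yl]cyclopenta-1,4-dien-1-olate | [K+].CC1=C([C@@H](C)CCCO[Si](c2ccccc2)(c2ccccc2)C(C)(C)C)C([O-])=CC1 | intermediate
9 | 5-hydroxy-3-methyl-2-[(2S)-5-(TBDPS-oxy)pentan-2-yl]cyclopent-2-en-1-one, both C5 epimers | CC1=C([C@@H](C)CCCO[Si](c2ccccc2)(c2ccccc2)C(C)(C)C)C(=O)C(O)C1 | intermediate
10 | methyl (2Z)-3-methyl-5-oxo-2-[(2S)-5-(TBDPS-oxy)pentan-2-yl]pent-2-enoate | COC(=O)/C([C@@H](C)CCCO[Si](c1ccccc1)(c1ccccc1)C(C)(C)C)=C(/C)CC=O | intermediate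
11 | methyl (2Z)-5,5-dimethoxy-3-methyl-2-[(2S)-5-(TBDPS-oxy)pentan-2-yl]pent-2-enoate | COC(=O)/C([C@@H](C)CCCO[Si](c1ccccc1)(c1ccccc1)C(C)(C)C)=C(/C)CC(OC)OC | intermediate
12 | (2Z)-5,5-dimethoxy-3-methyl-2-[(2S)-5-(TBDPS-oxy)pentan-2-yl]pent-2-en-1-ol | OC/C([C@@H](C)CCCO[Si](c1ccccc1)(c1ccccc1)C(C)(C)C)=C(/C)CC(OC)OC | intermediate
13 | (2Z)-5,5-dimethoxy-3-methyl-2-[(2S)-5-(TBDPS-oxy)pentan-2-yl]pent-2-enal | O=C/C([C@@H](C)CCCO[Si](c1ccccc1)(c1ccccc1)C(C)(C)C)=C(/C)CC(OC)OC | intermediate
14 | 2-(prop-2-yn-1-yloxy)oxane, racemic | C#CCOC1CCCCO1 | starting material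
15 | methyl[3-(oxan-2-yloxy)prop-1-yn-1-yl]zinc | C[Zn]C#CCOC1CCCCO1 | intermediate
16 | (4S,5Z)-8,8-dimethoxy-6-methyl-1-(oxan-2-yloxy)-5-[(2S)-5-(TBDPS-oxy)pentan-2-yl]oct-5-en-2-yn-4-ol, both epimers at the oxanyl acetal carbon | O(C1CCCCO1)CC#C[C@H](O)/C([C@@H](C)CCCO[Si](c2ccccc2)(c2ccccc2)C(C)(C)C)=C(/C)CC(OC)OC | intermediate
17 | (4S,5Z)-8,8-dimethoxy-6-methyl-5-[(2S)-5-(TBDPS-oxy)pentan-2-yl]octa-1,2,5-trien-4-ol | C=C=C[C@H](O)/C([C@@H](C)CCCO[Si](c1ccccc1)(c1ccccc1)C(C)(C)C)=C(/C)CC(OC)OC | intermediate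
18 | TBS ether of 17, (4S,5Z)-4-(TBS-oxy)-8,8-dimethoxy-6-methyl-5-[(2S)-5-(TBDPS-oxy)pentan-2-yl]octa-1,2,5-triene | C=C=C[C@H](O[Si](C)(C)C(C)(C)C)/C([C@@H](C)CCCO[Si](c1ccccc1)(c1ccccc1)C(C)(C)C)=C(/C)CC(OC)OC | intermediate
19 | 1-[(3Z,5S)-5-(TBS-oxy)-1-methoxy-3-methyl-4-[(2S)-5-(TBDPS-oxy)pentan-2-yl]octa-3,6,7-trien-1-yl]-2,4,6-trimethylpyridinium triflate, both epimers at C1 | C=C=C[C@H](O[Si](C)(C)C(C)(C)C)/C([C@@H](C)CCCO[Si](c1ccccc1)(c1ccccc1)C(C)(C)C)=C(/C)CC(OC)[n+]1c(C)cc(C)cc1C.[O-]S(=O)(=O)C(F)(F)F | intermediate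
20 | (3Z,5S)-5-(TBS-oxy)-3-methyl-4-[(2S)-5-(TBDPS-oxy)pentan-2-yl]octa-3,6,7-trienal | C=C=C[C@H](O[Si](C)(C)C(C)(C)C)/C([C@@H](C)CCCO[Si](c1ccccc1)(c1ccccc1)C(C)(C)C)=C(/C)CC=O | intermediate
21 | (3aR,4S,7aR)-4-(TBS-oxy)-5-[(2S)-5-(TBDPS-oxy)pentan-2-yl]-6-methyl-3-methylidene-3a,4,7,7a-tetrahydro-1-benzofuran-2(3H)-one | C=C1C(=O)O[C@@H]2CC(C)=C([C@@H](C)CCCO[Si](c3ccccc3)(c3ccccc3)C(C)(C)C)[C@@H](O[Si](C)(C)C(C)(C)C)[C@H]12 | intermediate
22 | (3aS,4S,7aR)-4-hydroxy-5-[(2S)-5-hydroxypentan-2-yl]-6-methyl-3-methylidene-3a,4,7,7a-tetrahydro-1-benzofuran-2(3H)-one | C=C1C(=O)O[C@@H]2CC(C)=C([C@@H](C)CCCO)[C@@H](O)[C@H]12 | intermediate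
23 | (4S)-4-[(3aR,4S,7aR)-6-methyl-3-methylidene-4-(2-methylpropanoyloxy)-2-oxo-2,3,3a,4,7,7a-hexahydro-1-benzofuran-5-yl]pentyl 2-methylpropanoate | C=C1C(=O)O[C@@H]2CC(C)=C([C@@H](C)CCCOC(=O)C(C)C)[C@@H](OC(=O)C(C)C)[C@H]12 | target

**Count and risks**

Total step count: 14. Longest linear sequence: 14 steps from 1 (2 and 14 are commercial partners).

The three steps most likely to fail:

Step 12. At 120 °C the β,γ-unsaturated aldehyde may isomerise into conjugation or lose CO before oxidative cyclisation, and facial control by the C4 silyloxy group may be incomplete. The fallback sets out from 20 and returns at 21, and it forms the C3a–C7a bond by allylmetal addition at room temperature instead of by a metallacycle. Me3Si–SnBu3 with [(η3-C3H5)PdCl]2 in THF should add silicon to the central and tin to the terminal allene carbon; the allylstannane so formed adds through its γ-carbon to the aldehyde and gives, after work-up, the cis-configured 2-(1-trimethylsilylvinyl)cyclohexenol F1. N-Iodosuccinimide in MeCN exchanges silicon for iodine to give the vinyl iodide F2. Pd(PPh3)4, CO (1 atm) and Et3N in THF then close the lactone by carbonylative lactonisation to 21.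

Step 9. Addition to the hindered, fully substituted enal may be slow, so that uncatalysed racemic addition competes, and the Lewis acidic zinc may isomerise the Z enal. The fallback sets out from 13 and returns at 16, and it sets C4 by ketone reduction instead of by C–C bond formation. The lithium acetylide of 14 (n-BuLi, THF, −78 °C) is added to 13 to give the carbinol as both C4 epimers F3. Dess–Martin periodinane gives the ynone F4. Corey–Bakshi–Shibata reduction (2-methyl-CBS-oxazaborolidine of the required antipode, catecholborane, toluene, −78 °C) then returns 16, the small alkynyl and the large tetrasubstituted alkenyl group being well differentiated.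

Step 6. Hemiketal formation at the conjugated, α-branched ketone may be sluggish, so that cleavage stalls or lead tetraacetate attacks elsewhere, and the aldehyde ester may lose its alkene geometry through enolisation during acetalisation. The fallback sets out from 9 and returns at 13, bypassing 11 and 12, and it uses glycol cleavage instead of ketol cleavage. Luche reduction (NaBH4, CeCl3·7H2O, MeOH, −40 °C) gives the diol F5 as a diastereomer mixture. NaIO4 in aqueous THF opens it to the Z-dialdehyde F6. The saturated aldehyde is then acetalised in preference to the hindered enal (MeOSiMe3, Me3SiOTf cat., CH2Cl2, −78 °C) to give 13.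

**Further compounds**

F1 | step 12 | cyclohexenol with the ring configuration of 21: 5-(TBS-oxy)-3-methyl-4-[(2S)-5-(TBDPS-oxy)pentan-2-yl]-6-[1-(trimethylsilyl)ethenyl]cyclohex-3-en-1-ol, OH and silylvinyl cis, OTBS and silylvinyl trans | C=C([Si](C)(C)C)[C@@H]1[C@H](O)CC(C)=C([C@@H](C)CCCO[Si](c2ccccc2)(c2ccccc2)C(C)(C)C)[C@H]1O[Si](C)(C)C(C)(C)C
F2 | step 12 | the corresponding 6-(1-iodoethenyl)cyclohex-3-en-1-ol, same ring configuration | C=C(I)[C@@H]1[C@H](O)CC(C)=C([C@@H](C)CCCO[Si](c2ccccc2)(c2ccccc2)C(C)(C)C)[C@H]1O[Si](C)(C)C(C)(C)C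
F3 | step 9 | (5Z)-8,8-dimethoxy-6-methyl-1-(oxan-2-yloxy)-5-[(2S)-5-(TBDPS-oxy)pentan-2-yl]oct-5-en-2-yn-4-ol, both C4 epimers | O(C1CCCCO1)CC#CC(O)/C([C@@H](C)CCCO[Si](c2ccccc2)(c2ccccc2)C(C)(C)C)=C(/C)CC(OC)OC
F4 | step 9 | (5Z)-8,8-dimethoxy-6-methyl-1-(oxan-2-yloxy)-5-[(2S)-5-(TBDPS-oxy)pentan-2-yl]oct-5-en-2-yn-4-one | O(C1CCCCO1)CC#CC(=O)/C([C@@H](C)CCCO[Si](c2ccccc2)(c2ccccc2)C(C)(C)C)=C(/C)CC(OC)OC
F5 | step 6 | 4-methyl-3-[(2S)-5-(TBDPS-oxy)pentan-2-yl]cyclopent-3-ene-1,2-diol, diastereomer mixture | CC1=C([C@@H](C)CCCO[Si](c2ccccc2)(c2ccccc2)C(C)(C)C)C(O)C(O)C1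
F6 | step 6 | (2Z)-3-methyl-2-[(2S)-5-(TBDPS-oxy)pentan-2-yl]pent-2-enedial | O=C/C([C@@H](C)CCCO[Si](c1ccccc1)(c1ccccc1)C(C)(C)C)=C(/C)CC=O
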